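The target, counted here together with its crystals, is what you want from the flask, and time, partner and starting material could move it.

| setting | east | south | flask |
|---|---|---|---|
| starting material | 6.7 mM | 15 mM | 10 mM |
| partner | 13 mM | 13 mM | 13.0 mM |
| remark | run made earlier | run made earlier |  |
| time |  |  | 10 d |

| run | time / d | target / % | crystals / % | starting material / % |
|---|---|---|---|---|
| east | 0.417 | 10.1 | 0.2 | 69.9 |
| east | 1.25 | 41.4 | 0 | 33.9 |
| east | 2.00 | 61.3 | 13.0 | 17.6 |
| east | 3.00 | 76.8 | 28.3 | 7.1 |
| east | 5.00 | 87.8 | 40.1 | 1.3 |
| east | 6.00 | 90.2 | 43.0 | 0.8 |
| south | 0.417 | 9.5 | 0.4 | 69.9 |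
| south | 1.25 | 36.1 | 13.3 | 33.3 |
| south | 2.00 | 50.9 | 27.8 | 18.2 |
| south | 3.00 | 60.7 | 39.5 | 7.8 |
| south | 5.00 | 69.9 | 48.1 | 1.0 |
| south | 6.00 | 71.9 | 50.6 | 0.4 |

(each reading ± 0.3 percentage points)

- how much target and crystals together there is at 10 d, in percent of the starting material charged
- concentration of target in solution at 10 d, in percent of saturation

- what is said of target includes crystals
- crystals is a solid; its amount is given per volume of the solution

Take time first. In the east run the last day added 2.4 percentage points with 0.8% of starting material left, so by hand you expect the flask at 10 d to stand close to its end share.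

Partner is 13.0 mM in both runs and in the flask, so the readings never turn it. If one partner goes into each target, the yield is capped at c(partner)/c(starting material): 86.7% in south, but 130%, no cap, in the flask, where starting material is the limiting reagent.

Starting material is the setting the runs do turn. At 1.25 d east has lost 66.1% of it but shows 41.4% target, so an intermediate stands between them. Suppose a loss takes two intermediate together while the target step takes one. Then, at fixed partner, the zero of the scale is a vanishing charge, and I take the lost share as roughly proportional to the charge, an assumption that needs partner to stay near its own charge. East misses 9.80% at 6.7 mM in its last reading, at 6.00 d, when some of this may still be on its way to target, which gives 0.0146 mM⁻¹, the specific loss: the share missing per mM of starting material charged. South misses 28.1% in its last reading, more than the 21.9% this gives, but south also has its cap.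

For the flask I reckon a loss of 14.6%, so 85.4%. Dissolved target in south reads near 3.20 mM at its last reading, which I take as saturation, and this is below the 8.54 mM I reckon for the flask, so I expect crystals and 100% of saturation.

The forecast has 87% and 100%, in its words: “Dissolved target (target minus crystals) plateaus near 3.2 mM in both runs”.

The flask gives 86.3% and 100%.

    starting material → intermediate (k = 0.0360 h⁻¹)
    crystals ⇌ target, rate k2*(cs2 - [target]) while solid is left; crystals form when [target] > cs2 (solubility = 3.20 mM, k = 0.870 h⁻¹)
    2 intermediate → homo product (k = 2.90 M⁻¹ h⁻¹)
    partner + intermediate → target (k = 6.60 M⁻¹ h⁻¹)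

The flask's specific loss at 10 d is 0.0137 mM⁻¹, beside 0.0146 mM⁻¹ read from east at 6.00 d. Its missing 13.7% is mainly homo product: the same flask without that step reaches 99.3% in place of 86.3%, which accounts for 95% of what is missing. Now charge a second flask with 2.5 mM of starting material and the same partner. The specific loss predicts 3.65% lost, so 96.3%; the computed flask gives 97.3%.

All runs are calculated from invented constants.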